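Every ring of the pentamer has an oxygen-bearing carbon lying between two hydroxylated carbons: the diaryl-ether carbon (C–OAr) of rings A–D and the middle C–OH of the 3,4,5-triol ring E. The ten flanking aryl C–OH bonds are traced back to aryl C–CHO bonds. A single peracid treatment converts the ten formyl groups of a decaaldehyde into formate esters by aryl migration, making ten aryl C–O bonds and no ring. The decaaldehyde, a pentameric 2,6-diformyl-1,4-phenylene ether, is assembled by four fluoride displacements activated by those same formyl pairs; its two other oxygens (para on A, central on E) are benzyl ethers, so the end game is acid-catalysed methanolysis and hydrogenolysis.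

Key step: step 15

Assumption: the target has no stereocentre and no isolable axis, so "single enantiomer" is read as the achiral compound itself and no stereocontrol is needed.

Notation: a "unit" is a 2,6-diformyl-1,4-phenylene ring. Its C1 (between the two CHO groups) carries the oxygen pointing to the ring E end, and its C4 carries the oxygen pointing to the ring A end. Ring A is the terminal ring with the free para oxygen; ring E is the ring that becomes the 3,4,5-triol.

Protecting groups: benzyl ethers (not methyl ethers) sit on the para oxygen of A and the central oxygen of E, because they leave by neutral hydrogenolysis and spare the air-sensitive dodecaol a Lewis-acid dealkylation. 4-Methoxybenzyl (PMB) is the temporary group on the growing chain phenol. The acetate serves only the radical bromination.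

Step 1
Reactants: 1 4-fluoro-3,5-dimethylphenol; 2 acetic anhydride
Product: 3 4-fluoro-3,5-dimethylphenyl acetate
Conditions: Ac2O, pyridine, DMAP (cat.), CH2Cl2, 0 °C to rt
Reagents that add atoms: acetic anhydride, CC(=O)OC(C)=O
Why: O-acylation of the phenol (nucleophilic acyl substitution) masks the OH and lowers the ring electron density, so that step 2 attacks the methyl groups by the radical chain and not the ring.

Step 2
Reactants: 3 4-fluoro-3,5-dimethylphenyl acetate; 4 N-bromosuccinimide
Product: 5 3,5-bis(dibromomethyl)-4-fluorophenyl acetate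
Conditions: NBS (4.4 equiv), AIBN (cat.), PhCF3, reflux, hν
Reagents that add atoms: N-bromosuccinimide, O=C1CCC(=O)N1Br
Why: Wohl–Ziegler radical bromination should put two bromine atoms on each benzylic methyl, a third being disfavoured sterically and electronically, while the acetate and fluorine keep electrophilic ring bromination slow.

Step 3
Reactants: 5 3,5-bis(dibromomethyl)-4-fluorophenyl acetate
Product: 7 2-fluoro-5-hydroxybenzene-1,3-dicarbaldehyde, via 4-fluoro-3,5-diformylphenyl acetate 6 (not isolated)
Conditions: AgNO3 (4.4 equiv), acetone/H2O, 60 °C, dark; filter; then 2 M H2SO4, 60 °C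
Reagents that add atoms: water, O
Why: Silver-assisted hydrolysis of the two benzal dibromides gives the aldehydes and acid-catalysed ester hydrolysis then frees the phenol, the medium staying acidic so that no oxygen nucleophile attacks the now doubly activated C–F carbon.

Step 4
Reactants: 7 2-fluoro-5-hydroxybenzene-1,3-dicarbaldehyde; 8 4-methoxybenzyl chloride
Product: 9 2-fluoro-5-[(4-methoxybenzyl)oxy]benzene-1,3-dicarbaldehyde (chain-extension monomer)
Conditions: PMBCl (1.5 equiv), K2CO3, NaI (cat.), MeCN, rt
Reagents that add atoms: 4-methoxybenzyl chloride, COc1ccc(CCl)cc1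
Why: Williamson ether synthesis through the benzylic iodide formed in situ; as a phenoxide 7 is a deactivated SNAr acceptor, and fast alkylation at room temperature in acetonitrile should outrun attack of the phenoxide on the fluoride of the product.

Step 5
Reactants: 7 2-fluoro-5-hydroxybenzene-1,3-dicarbaldehyde; 10 benzyl bromide
Product: 11 5-(benzyloxy)-2-fluorobenzene-1,3-dicarbaldehyde (ring A unit)
Conditions: BnBr (1.3 equiv), K2CO3, MeCN, rt
Reagents that add atoms: benzyl bromide, BrCc1ccccc1
Why: Williamson ether synthesis with a reactive benzylic bromide, again faster at room temperature than any phenoxide–fluoride substitution.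

Step 6
Reactants: 9 2-fluoro-5-[(4-methoxybenzyl)oxy]benzene-1,3-dicarbaldehyde; 12 benzyl alcohol
Product: 13 2-(benzyloxy)-5-[(4-methoxybenzyl)oxy]benzene-1,3-dicarbaldehyde
Conditions: BnOH (1.5 equiv), Cs2CO3, 4 Å MS, DMF, rt to 40 °C
Reagents that add atoms: benzyl alcohol, OCc1ccccc1
Why: Nucleophilic aromatic substitution (addition–elimination through a Meisenheimer adduct) of the fluoride between two formyl groups by benzyl alkoxide, which the carbonate generates only in low concentration so that hydride transfer to the aldehydes stays slow.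

Step 7
Reactants: 13 2-(benzyloxy)-5-[(4-methoxybenzyl)oxy]benzene-1,3-dicarbaldehyde
Product: 14 2-(benzyloxy)-5-hydroxybenzene-1,3-dicarbaldehyde (ring E unit)
Conditions: TFA (10% v/v), pentamethylbenzene, CH2Cl2, 0 °C
Reagents that add atoms: none
Why: Acidolysis of the PMB aryl ether (ionisation to the stabilised 4-methoxybenzyl cation, trapped by Friedel–Crafts alkylation of pentamethylbenzene); the plain benzyl ether and the aldehydes should survive because a benzyl cation does not form under these conditions.

Step 8
Reactants: 14 2-(benzyloxy)-5-hydroxybenzene-1,3-dicarbaldehyde; 9 2-fluoro-5-[(4-methoxybenzyl)oxy]benzene-1,3-dicarbaldehyde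
Product: 15 PMB-protected D–E dimer, 2-(benzyloxy)-5-{2,6-diformyl-4-[(4-methoxybenzyl)oxy]phenoxy}benzene-1,3-dicarbaldehyde
Conditions: Cs2CO3, DMF, 50 °C
Reagents that add atoms: none
Why: Nucleophilic aromatic substitution by addition–elimination: the caesium phenoxide of 14 adds to the fluorine-bearing carbon of 9, both ortho formyl groups stabilise the Meisenheimer adduct, and fluoride leaves, so the hindered diaryl ether should form without a metal catalyst.

Step 9
Reactants: 15 PMB-protected D–E dimer
Product: 16 D–E dimer phenol, 2-(benzyloxy)-5-(2,6-diformyl-4-hydroxyphenoxy)benzene-1,3-dicarbaldehyde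
Conditions: TFA (10% v/v), pentamethylbenzene, CH2Cl2, 0 °C
Reagents that add atoms: none
Why: Acidolysis of the PMB ether as in step 7, to which the diaryl ether, the four aldehydes and the benzyl ether are inert.

Step 10
Reactants: 16 D–E dimer phenol; 9 2-fluoro-5-[(4-methoxybenzyl)oxy]benzene-1,3-dicarbaldehyde
Product: 17 PMB-protected C–D–E trimer (hexaaldehyde), PMBO-(unit C)-O-(unit D)-O-(unit E)-OBn
Conditions: Cs2CO3, DMF, 50 °C
Reagents that add atoms: none
Why: SNAr as in step 8; a slight excess of 9 and the moderate temperature should keep aryloxide exchange at the existing formyl-activated ether carbon well behind fluoride displacement.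

Step 11
Reactants: 17 PMB-protected C–D–E trimer
Product: 18 C–D–E trimer phenol (hexaaldehyde), HO-(unit C)-O-(unit D)-O-(unit E)-OBn
Conditions: TFA (10% v/v), pentamethylbenzene, CH2Cl2, 0 °C
Reagents that add atoms: none
Why: Acidolysis of the PMB ether with cation capture by pentamethylbenzene, selective over the benzyl ether as in step 7.

Step 12
Reactants: 18 C–D–E trimer phenol; 9 2-fluoro-5-[(4-methoxybenzyl)oxy]benzene-1,3-dicarbaldehyde
Product: 19 PMB-protected B–C–D–E tetramer (octaaldehyde), PMBO-(unit B)-O-(unit C)-O-(unit D)-O-(unit E)-OBn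
Conditions: Cs2CO3, DMF, 50 °C
Reagents that add atoms: none
Why: SNAr of the trimer phenoxide on the doubly formyl-activated fluoride, fluoride being a far better nucleofuge in the addition-limited mechanism than the internal aryloxides.

Step 13
Reactants: 19 PMB-protected B–C–D–E tetramer
Product: 20 B–C–D–E tetramer phenol (octaaldehyde), HO-(unit B)-O-(unit C)-O-(unit D)-O-(unit E)-OBn
Conditions: TFA (10% v/v), pentamethylbenzene, CH2Cl2, 0 °C
Reagents that add atoms: none
Why: Acidolysis of the PMB ether as in step 7, leaving the three diaryl ethers, eight aldehydes and the benzyl ether untouched.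

Step 14
Reactants: 20 B–C–D–E tetramer phenol; 11 5-(benzyloxy)-2-fluorobenzene-1,3-dicarbaldehyde
Product: 21 A–B–C–D–E decaaldehyde, BnO-(unit A)-O-(unit B)-O-(unit C)-O-(unit D)-O-(unit E)-OBn
Conditions: Cs2CO3, DMF, 50–60 °C
Reagents that add atoms: none
Why: Final SNAr of the tetramer phenoxide on the fluoride of 11, which installs ring A with its para oxygen already carrying the benzyl group that lasts to the end.

Step 15
Reactants: 21 A–B–C–D–E decaaldehyde; 22 3-chloroperoxybenzoic acid
Product: 23 A–B–C–D–E decaformate, 21 with each CHO replaced by OCHO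
Conditions: mCPBA (water-free, 15 equiv), Na2HPO4 (powder), CH2Cl2, 0 to 35 °C, dark; cold Na2SO3 / pH 7 buffer wash
Reagents that add atoms: 3-chloroperoxybenzoic acid, OOC(=O)c1cccc(Cl)c1
Why: Baeyer–Villiger (Dakin-type) oxidation: the peracid adds to each formyl carbon to give a Criegee peroxyhemiacetal, and the aryl ipso carbon migrates to the proximal peroxide oxygen as 3-chlorobenzoate departs, leaving an aryl formate. The closest known reaction is the mCPBA oxidation of ortho-alkoxy- and ortho-aryloxybenzaldehydes to aryl formates, the usual sequel to SNAr couplings of fluorobenzaldehydes; here it is run ten times in one molecule. No ring closes and no stereocentre forms. The selectivity needed is aryl over hydride migration at all ten sites, and it is secured by the ether oxygen ortho to every formyl group (OBn on ring E, OAr on rings A–D), whose lone pair supports the electron-deficient migrating carbon. The first oxidation on a ring also removes a meta formyl acceptor, so the second should be easier than the first. The water-free, phosphate-buffered medium keeps the formates intact, so that no free phenol meets the oxidant.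

Step 16
Reactants: 23 A–B–C–D–E decaformate
Product: 25 CNP0308003.0 (dodecahydroxy pentamer), via dibenzyl ether decaol 24 (not isolated)
Conditions: HCl (cat., 1.25 M in MeOH), degassed MeOH/THF, rt, Ar; then 10% Pd/C, H2 (1 atm), rt; filter and concentrate under Ar
Reagents that add atoms: none
Why: Acid-catalysed transesterification of the ten labile aryl formates with methanol, then palladium-catalysed hydrogenolysis of the two benzyl ethers in the same pot, the acidic, reducing, oxygen-free medium protecting the polyphenol from autoxidation to quinones.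

Compound list
1 | 4-fluoro-3,5-dimethylphenol | Cc1cc(O)cc(C)c1F | starting material
2 | acetic anhydride | CC(=O)OC(C)=O | starting material
3 | 4-fluoro-3,5-dimethylphenyl acetate | CC(=O)Oc1cc(C)c(F)c(C)c1 | intermediate
4 | N-bromosuccinimide | O=C1CCC(=O)N1Br | starting material
5 | 3,5-bis(dibromomethyl)-4-fluorophenyl acetate | CC(=O)Oc1cc(C(Br)Br)c(F)c(C(Br)Br)c1 | intermediate
6 | 4-fluoro-3,5-diformylphenyl acetate (formed in the flask in step 3) | CC(=O)Oc1cc(C=O)c(F)c(C=O)c1 | intermediate
7 | 2-fluoro-5-hydroxybenzene-1,3-dicarbaldehyde | Oc1cc(C=O)c(F)c(C=O)c1 | intermediate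
8 | 4-methoxybenzyl chloride | COc1ccc(CCl)cc1 | starting material
9 | 2-fluoro-5-[(4-methoxybenzyl)oxy]benzene-1,3-dicarbaldehyde | COc1ccc(COc2cc(C=O)c(F)c(C=O)c2)cc1 | intermediate
10 | benzyl bromide | BrCc1ccccc1 | starting material
11 | 5-(benzyloxy)-2-fluorobenzene-1,3-dicarbaldehyde | O=Cc1cc(OCc2ccccc2)cc(C=O)c1F | intermediate
12 | benzyl alcohol | OCc1ccccc1 | starting material
13 | 2-(benzyloxy)-5-[(4-methoxybenzyl)oxy]benzene-1,3-dicarbaldehyde | COc1ccc(COc2cc(C=O)c(OCc3ccccc3)c(C=O)c2)cc1 | intermediate
14 | 2-(benzyloxy)-5-hydroxybenzene-1,3-dicarbaldehyde | Oc1cc(C=O)c(OCc2ccccc2)c(C=O)c1 | intermediate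
15 | PMB-protected D–E dimer (tetraaldehyde) | COc1ccc(COc2cc(C=O)c(Oc3cc(C=O)c(OCc4ccccc4)c(C=O)c3)c(C=O)c2)cc1 | intermediate
16 | D–E dimer phenol (tetraaldehyde) | Oc1cc(C=O)c(Oc2cc(C=O)c(OCc3ccccc3)c(C=O)c2)c(C=O)c1 | intermediate
17 | PMB-protected C–D–E trimer (hexaaldehyde) | COc1ccc(COc2cc(C=O)c(Oc3cc(C=O)c(Oc4cc(C=O)c(OCc5ccccc5)c(C=O)c4)c(C=O)c3)c(C=O)c2)cc1 | intermediate
18 | C–D–E trimer phenol (hexaaldehyde) | Oc1cc(C=O)c(Oc2cc(C=O)c(Oc3cc(C=O)c(OCc4ccccc4)c(C=O)c3)c(C=O)c2)c(C=O)c1 | intermediate
19 | PMB-protected B–C–D–E tetramer (octaaldehyde) | COc1ccc(COc2cc(C=O)c(Oc3cc(C=O)c(Oc4cc(C=O)c(Oc5cc(C=O)c(OCc6ccccc6)c(C=O)c5)c(C=O)c4)c(C=O)c3)c(C=O)c2)cc1 | intermediate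
20 | B–C–D–E tetramer phenol (octaaldehyde) | Oc1cc(C=O)c(Oc2cc(C=O)c(Oc3cc(C=O)c(Oc4cc(C=O)c(OCc5ccccc5)c(C=O)c4)c(C=O)c3)c(C=O)c2)c(C=O)c1 | intermediate
21 | A–B–C–D–E decaaldehyde, benzyl ethers at A-para and E-central oxygen | C(Oc1cc(C=O)c(Oc2cc(C=O)c(Oc3cc(C=O)c(Oc4cc(C=O)c(Oc5cc(C=O)c(OCc6ccccc6)c(C=O)c5)c(C=O)c4)c(C=O)c3)c(C=O)c2)c(C=O)c1)c1ccccc1 | intermediate
22 | 3-chloroperoxybenzoic acid | OOC(=O)c1cccc(Cl)c1 | starting material
23 | A–B–C–D–E decaformate, benzyl ethers at A-para and E-central oxygen | C(Oc1cc(OC=O)c(Oc2cc(OC=O)c(Oc3cc(OC=O)c(Oc4cc(OC=O)c(Oc5cc(OC=O)c(OCc6ccccc6)c(OC=O)c5)c(OC=O)c4)c(OC=O)c3)c(OC=O)c2)c(OC=O)c1)c1ccccc1 | intermediate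
24 | dibenzyl ether decaol (formed in the flask in step 16) | C(Oc1cc(O)c(Oc2cc(O)c(Oc3cc(O)c(Oc4cc(O)c(Oc5cc(O)c(OCc6ccccc6)c(O)c5)c(O)c4)c(O)c3)c(O)c2)c(O)c1)c1ccccc1 | intermediate
25 | CNP0308003.0 (achiral) | Oc1cc(O)c(Oc2cc(O)c(Oc3cc(O)c(Oc4cc(O)c(Oc5cc(O)c(O)c(O)c5)c(O)c4)c(O)c3)c(O)c2)c(O)c1 | target

Total steps: 16. Longest linear sequence: 15 (steps 1–4 and 6–16; step 5 is a one-step branch to 11).

Steps most likely to fail

Step 15. Hydride migration may compete with aryl migration in one or more of the ten Criegee adducts, leaving carboxylic acids that cannot be repaired. Formates may also hydrolyse in the oxidising medium, after which the freed phenols would be over-oxidised. The fallback sets out from 21 and comes back at 24. It turns the aldehydes into methyl ketones, where aryl migration wins over methyl migration and no acid can arise. Addition of MeMgBr (THF, −78 °C) to 21 should give the deca(1-hydroxyethyl) pentamer F1 (diastereomer mixture; the carbinol centres are erased in the next operation). Dess–Martin oxidation should give the decaacetyl pentamer F2. Baeyer–Villiger oxidation with mCPBA and catalytic TFA (CH2Cl2, reflux) should give the decaacetate pentamer F3. Acidic methanolysis of F3 under the conditions of step 16 gives 24, which is hydrogenolysed to 25 in the same pot.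

Step 2. The radical chain may stop unevenly at the two methyl groups (tri- and pentabrominated material) or drift towards electrophilic ring bromination, giving mixtures that are hard to separate. The fallback sets out from 3 and comes back at 6, hence 7. It fixes the aldehyde oxidation level with an oxidant and not with the bromine count. NBS (2.1 equiv, AIBN, PhCF3, 80 °C) should give 3,5-bis(bromomethyl)-4-fluorophenyl acetate F4. N-Methylmorpholine N-oxide (MeCN, 4 Å MS, rt) should oxidise both benzylic bromides to give 6, isolated in this variant. Hydrolysis of 6 with 2 M H2SO4 in acetone/H2O at 60 °C then gives 7.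

Step 14. The bulky, poorly soluble and weakly nucleophilic tetramer phenoxide may displace fluoride slowly, which gives aryloxide exchange at the internal activated ether carbons time to scramble the chain length. The fallback sets out from 7, uses 11 and 18, and comes back at 21; steps 12 and 13 are then not needed. It is a convergent 3 + 2 coupling with a smaller nucleophile and a more electrophilic fluoride. Acetalisation of 7 (ethylene glycol, TsOH, toluene, Dean–Stark) should give 3,5-di(1,3-dioxolan-2-yl)-4-fluorophenol F5, whose C–F bond is no longer activated. Its phenoxide couples with 11 (Cs2CO3, DMF, 50 °C) to give the acetal-masked A–B dimer fluoride F6. Aqueous HCl/THF unmasks the A–B dimer fluoride F7, 5-[4-(benzyloxy)-2,6-diformylphenoxy]-2-fluorobenzene-1,3-dicarbaldehyde. Coupling of F7 with the trimer phenol 18 (Cs2CO3, DMF, 40 °C) gives 21.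

Further compounds
F1 | step 15 | deca(1-hydroxyethyl) analogue of 21 (each CHO replaced by CH(OH)CH3; diastereomer mixture, configuration undefined) | C(Oc1cc(C(C)O)c(Oc2cc(C(C)O)c(Oc3cc(C(C)O)c(Oc4cc(C(C)O)c(Oc5cc(C(C)O)c(OCc6ccccc6)c(C(C)O)c5)c(C(C)O)c4)c(C(C)O)c3)c(C(C)O)c2)c(C(C)O)c1)c1ccccc1
F2 | step 15 | decaacetyl analogue of 21 (each CHO replaced by C(O)CH3) | C(Oc1cc(C(C)=O)c(Oc2cc(C(C)=O)c(Oc3cc(C(C)=O)c(Oc4cc(C(C)=O)c(Oc5cc(C(C)=O)c(OCc6ccccc6)c(C(C)=O)c5)c(C(C)=O)c4)c(C(C)=O)c3)c(C(C)=O)c2)c(C(C)=O)c1)c1ccccc1
F3 | step 15 | decaacetate analogue of 23 (each OCHO replaced by OC(O)CH3) | C(Oc1cc(OC(C)=O)c(Oc2cc(OC(C)=O)c(Oc3cc(OC(C)=O)c(Oc4cc(OC(C)=O)c(Oc5cc(OC(C)=O)c(OCc6ccccc6)c(OC(C)=O)c5)c(OC(C)=O)c4)c(OC(C)=O)c3)c(OC(C)=O)c2)c(OC(C)=O)c1)c1ccccc1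
F4 | step 2 | 3,5-bis(bromomethyl)-4-fluorophenyl acetate | CC(=O)Oc1cc(CBr)c(F)c(CBr)c1
F5 | step 14 | 3,5-di(1,3-dioxolan-2-yl)-4-fluorophenol | Oc1cc(C2OCCO2)c(F)c(C2OCCO2)c1
F6 | step 14 | 5-(benzyloxy)-2-[3,5-di(1,3-dioxolan-2-yl)-4-fluorophenoxy]benzene-1,3-dicarbaldehyde | O=Cc1cc(OCc2ccccc2)cc(C=O)c1Oc1cc(C2OCCO2)c(F)c(C2OCCO2)c1
F7 | step 14 | 5-[4-(benzyloxy)-2,6-diformylphenoxy]-2-fluorobenzene-1,3-dicarbaldehyde | O=Cc1cc(OCc2ccccc2)cc(C=O)c1Oc1cc(C=O)c(F)c(C=O)c1
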